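**Retrosynthetic overview**

1. Target 23 comes from Pd(0) deallylation of bis-allyl ether 22. In 22 the pyran ring C (O1–C2–C3–C4–C4a–C8a) comes from the seven-membered ring of tetrahydro-1,4-benzoxazepine 17 (O1–C2–C3–N–C4–C4a–C8a). The nitrogen is deleted as N2, which forges C3–C4, the only C–C bond between the two halves.
2. Enabling feature: C3–C4 is a doubly benzylic bond, since C4 sits on C4a of ring A and C3 on C1' of ring B. An NH placed between them is therefore a dibenzylic secondary amine, the substrate type that extrudes N2 readily. C3 also becomes an arylglycinol-type C–N stereocentre that auxiliary chemistry can set.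
3. 17 comes from intramolecular reductive amination (N–C4), from sulfinamide 14 (C3–N, sets R), and from phenacyl ether 11 (O1–C2), made from phenol aldehyde 4 and bromoketone 10. Only C–O and C–N bonds are made before the key step.
4. 4 comes from 2,4-dihydroxybenzaldehyde and prenyl bromide. 10 comes from 2,4-dihydroxyacetophenone and 3-methylbut-2-enal.
5. Ring order: dimethylpyran ring D (step 3), seven-membered oxazepine ring (step 9), contraction to pyran ring C (step 10). Rings A and B are bought.

Key step: step 10

Assumption: isoflavan numbering (O1, C2, C3, C4, C4a to C8a, ring B C1' to C6') is used for all intermediates. Compound 18 and (S)-tert-butanesulfinamide are taken as commercial.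

**Step 1**
Reactants: 1 2,4-dihydroxybenzaldehyde; 2 1-bromo-3-methylbut-2-ene (prenyl bromide)
Product: 3 2,4-dihydroxy-3-(3-methylbut-2-enyl)benzaldehyde
Conditions: KOH (aq), 0 °C → rt
Reagents that add atoms: none
Why: C-allylation of the ambident resorcinolate in water goes preferentially to C3, the carbon flanked by both oxygens, and the O- and C5-prenylated isomers should be removable by chromatography.

**Step 2**
Reactants: 3 2,4-dihydroxy-3-(3-methylbut-2-enyl)benzaldehyde
Product: 4 4-(allyloxy)-2-hydroxy-3-(3-methylbut-2-enyl)benzaldehyde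
Conditions: allyl bromide (1.05 equiv), K2CO3, acetone, rt
Reagents that add atoms: allyl bromide, C=CCBr
Why: Williamson etherification; the 2-OH is held in a hydrogen bond to the formyl group and is flanked on both sides, so the mild base should alkylate only the 4-OH.

**Step 3**
Reactants: 5 2,4-dihydroxyacetophenone; 6 3-methylbut-2-enal
Product: 7 1-(5-hydroxy-2,2-dimethyl-2H-chromen-6-yl)ethanone
Conditions: ethylenediammonium diacetate (10 mol %), xylene, reflux
Reagents that add atoms: none
Why: Formal [3+3] chromene annulation (aldol-type condensation at C3, then oxa-6π electrocyclisation); the chelated 2-OH stays out, so the free 4-OH becomes the pyran oxygen and the angular 5-hydroxy isomer required for ring B/D should result.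

**Step 4**
Reactants: 7 1-(5-hydroxy-2,2-dimethyl-2H-chromen-6-yl)ethanone
Product: 8 1-[5-(allyloxy)-2,2-dimethyl-2H-chromen-6-yl]ethanone
Conditions: allyl bromide, K2CO3, DMF, 60 °C
Reagents that add atoms: allyl bromide, C=CCBr
Why: Williamson etherification under more forcing conditions overcomes the chelation of the only phenol present.

**Step 5**
Reactants: 8 1-[5-(allyloxy)-2,2-dimethyl-2H-chromen-6-yl]ethanone
Product: 10 1-[5-(allyloxy)-2,2-dimethyl-2H-chromen-6-yl]-2-bromoethanone, via silyl enol ether 9 (not isolated)
Conditions: LiHMDS, TMSCl, THF, −78 °C; then NBS, −78 → 0 °C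
Reagents that add atoms: N-bromosuccinimide, O=C1CCC(=O)N1Br; chlorotrimethylsilane, C[Si](C)(C)Cl (atoms only in intermediate 9)
Why: Kinetic enolate silylation followed by electrophilic bromination of the silyl enol ether, by far the most nucleophilic π bond present, so the chromene and allyl alkenes and the arene should be spared at low temperature.

**Step 6**
Reactants: 4 4-(allyloxy)-2-hydroxy-3-(3-methylbut-2-enyl)benzaldehyde; 10 1-[5-(allyloxy)-2,2-dimethyl-2H-chromen-6-yl]-2-bromoethanone
Product: 11 4-(allyloxy)-2-{2-[5-(allyloxy)-2,2-dimethyl-2H-chromen-6-yl]-2-oxoethoxy}-3-(3-methylbut-2-enyl)benzaldehyde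
Conditions: K2CO3, acetone, rt
Reagents that add atoms: none
Why: SN2 O-alkylation of the phenoxide by the phenacyl-type bromide makes O1–C2; weak base, room temperature and two electron-rich carbonyl partners should hold back the follow-up intramolecular aldol condensation (Rap–Stoermer reaction).

**Step 7**
Reactants: 11 keto aldehyde
Product: 12 1-[5-(allyloxy)-2,2-dimethyl-2H-chromen-6-yl]-2-[3-(allyloxy)-6-(1,3-dioxolan-2-yl)-2-(3-methylbut-2-enyl)phenoxy]ethanone
Conditions: (TMSOCH2)2, TMSOTf (5 mol %), CH2Cl2, −78 °C
Reagents that add atoms: 1,2-bis(trimethylsilyloxy)ethane, C[Si](C)(C)OCCO[Si](C)(C)C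
Why: TMSOTf-catalysed acetalisation with the bis-silyl glycol ether takes the aldehyde at low temperature, while the hindered conjugated aryl ketone and the alkenes should not react.

**Step 8**
Reactants: 12 dioxolane ketone
Product: 14 (S)-N-{(1R)-1-[5-(allyloxy)-2,2-dimethyl-2H-chromen-6-yl]-2-[3-(allyloxy)-6-(1,3-dioxolan-2-yl)-2-(3-methylbut-2-enyl)phenoxy]ethyl}-2-methylpropane-2-sulfinamide, via sulfinyl ketimine 13 (not isolated)
Conditions: (S)-t-BuS(O)NH2, Ti(OEt)4, THF, 70 °C; then NaBH4, −48 °C
Reagents that add atoms: (S)-tert-butanesulfinamide, CC(C)(C)[S@](=O)N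
Why: Titanium-mediated condensation and in situ borohydride reduction of the N-tert-butanesulfinyl ketimine proceed through the cyclic S=O-coordinated transition state with the aryl group as the large substituent, which for the (S)-auxiliary should set C3 as (R); the dioxolane keeps the more reactive aldehyde out of the condensation.

**Step 9**
Reactants: 14 sulfinamide
Product: 17 (3R)-8-(allyloxy)-3-[5-(allyloxy)-2,2-dimethyl-2H-chromen-6-yl]-9-(3-methylbut-2-enyl)-2,3,4,5-tetrahydro-1,4-benzoxazepine, via amino aldehyde 15 (not isolated), via cyclic aldimine 16 (not isolated)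
Conditions: HCl (dioxane), MeOH–H2O, 0 °C, short contact; then Et3N, MeOH, rt; NaBH4, 0 °C
Reagents that add atoms: none
Why: Mild acid cleaves the N–S bond and the acetal, the freed amino aldehyde condenses to the seven-membered aldimine, and borohydride reduces it (intramolecular reductive amination), which forms N–C4 without touching the C3 stereocentre.

**Step 10**
Reactants: 17 (3R)-tetrahydro-1,4-benzoxazepine; 18 N-(benzyloxy)-N-(pivaloyloxy)-4-(trifluoromethyl)benzamide
Product: 22 (3R)-7,2'-di-O-allyl ether of the target, via hydrazide adduct 19 (not isolated), via 1,1-diazene 20 (not isolated), via 1,6-diradical 21 (not isolated)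
Conditions: 18 (1.5 equiv), THF, 45 °C
Reagents that add atoms: none
Why: The secondary amine attacks the amide nitrogen of 18 (SN2 at N, pivalate leaves) to give 19, which expels benzyl 4-(trifluoromethyl)benzoate by a 1,2-shift of the benzyloxy group to the acyl carbon and leaves the 1,1-diazene 20; loss of N2 gives the singlet diradical 21 (centres C3 and C4), which collapses to the C3–C4 bond. The closest known reaction type is the nitrogen deletion of α-aryl secondary amines with anomeric amides, including ring contraction of 2-aryl pyrrolidines, piperidines and benzo-fused azacycles, together with the older N2 extrusion from cyclic 1,1-diazenes. The only ring closed is pyran ring C, by radical–radical recombination of the ends of the chain C3–C2–O1–C8a–C4a–C4 (1,6-closure, seven-membered ring contracted to six). No new stereocentre is created: C3 is carried over from 17 with retention, because C4 is delivered to the face of the planar C3 radical that nitrogen has just left, and collapse of the tethered singlet pair should outrun rotation about C2–C3, as in the stereoretentive contraction of 2,5-disubstituted pyrrolidines and 2,6-diarylpiperidines. Recombination must beat 1,5-hydrogen transfer, β-scission of C2–O1, tautomerisation of 20 to a hydrazone and addition to the four alkenes; the double benzylic stabilisation (ring A at C4, ring B at C3) makes N2 loss fast at mild temperature, the short C2–O1 tether keeps the radical ends in contact, and the reagent meets only one nucleophilic N–H because both phenols are masked.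

**Step 11**
Reactants: 22 (3R)-7,2'-di-O-allyl ether of the target
Product: 23 target, (3R)-7,2'-dihydroxy-8-(3-methylbut-2-enyl)-6'',6''-dimethylpyrano[2'',3'':4',3']isoflavan
Conditions: Pd(PPh3)4 (5 mol %), morpholine, THF, rt, under N2
Reagents that add atoms: none
Why: Tsuji–Trost-type deallylation; Pd(0) should ionise only the two unhindered aryl allyl ethers, whereas the prenyl group has no leaving group and the tertiary, ring-locked C–O bond of the dimethylchromene is poorly aligned for ionisation.

**Compound list**

1 | 2,4-dihydroxybenzaldehyde | O=Cc1ccc(O)cc1O | starting material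
2 | 1-bromo-3-methylbut-2-ene | CC(C)=CCBr | starting material
3 | 2,4-dihydroxy-3-(3-methylbut-2-enyl)benzaldehyde | CC(C)=CCc1c(O)ccc(C=O)c1O | intermediate
4 | 4-(allyloxy)-2-hydroxy-3-(3-methylbut-2-enyl)benzaldehyde | CC(C)=CCc1c(OCC=C)ccc(C=O)c1O | intermediate
5 | 2,4-dihydroxyacetophenone | CC(=O)c1ccc(O)cc1O | starting material
6 | 3-methylbut-2-enal | CC(C)=CC=O | starting material
7 | 1-(5-hydroxy-2,2-dimethyl-2H-chromen-6-yl)ethanone | CC(=O)c1ccc2c(c1O)C=CC(C)(C)O2 | intermediate
8 | 1-[5-(allyloxy)-2,2-dimethyl-2H-chromen-6-yl]ethanone | CC(=O)c1ccc2c(c1OCC=C)C=CC(C)(C)O2 | intermediate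
9 | trimethylsilyl enol ether of 8 (not isolated) | C=C(O[Si](C)(C)C)c1ccc2c(c1OCC=C)C=CC(C)(C)O2 | intermediate
10 | 1-[5-(allyloxy)-2,2-dimethyl-2H-chromen-6-yl]-2-bromoethanone | O=C(CBr)c1ccc2c(c1OCC=C)C=CC(C)(C)O2 | intermediate
11 | keto aldehyde (phenacyl ether of 4) | CC(C)=CCc1c(OCC=C)ccc(C=O)c1OCC(=O)c1ccc2c(c1OCC=C)C=CC(C)(C)O2 | intermediate
12 | 1,3-dioxolane of 11 | CC(C)=CCc1c(OCC=C)ccc(C2OCCO2)c1OCC(=O)c1ccc2c(c1OCC=C)C=CC(C)(C)O2 | intermediate
13 | (S)-N-tert-butanesulfinyl ketimine of 12 (not isolated) | CC(C)=CCc1c(OCC=C)ccc(C2OCCO2)c1OCC(=N[S@@](=O)C(C)(C)C)c1ccc2c(c1OCC=C)C=CC(C)(C)O2 | intermediate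
14 | (S at sulfur, R at carbon)-sulfinamide | CC(C)=CCc1c(OCC=C)ccc(C2OCCO2)c1OC[C@@H](c1ccc2c(c1OCC=C)C=CC(C)(C)O2)N[S@@](=O)C(C)(C)C | intermediate
15 | (R)-amino aldehyde (not isolated) | CC(C)=CCc1c(OCC=C)ccc(C=O)c1OC[C@@H](c1ccc2c(c1OCC=C)C=CC(C)(C)O2)N | intermediate
16 | (3R)-2,3-dihydro-1,4-benzoxazepine, cyclic aldimine (not isolated) | CC(C)=CCc1c(OCC=C)ccc2c1OC[C@@H](c1ccc3c(c1OCC=C)C=CC(C)(C)O3)N=C2 | intermediate
17 | (3R)-8-(allyloxy)-3-[5-(allyloxy)-2,2-dimethyl-2H-chromen-6-yl]-9-(3-methylbut-2-enyl)-2,3,4,5-tetrahydro-1,4-benzoxazepine | CC(C)=CCc1c(OCC=C)ccc2c1OC[C@@H](c1ccc3c(c1OCC=C)C=CC(C)(C)O3)NC2 | intermediate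
18 | N-(benzyloxy)-N-(pivaloyloxy)-4-(trifluoromethyl)benzamide | CC(C)(C)C(=O)ON(OCc1ccccc1)C(=O)c1ccc(cc1)C(F)(F)F | starting material
19 | N-benzyloxy hydrazide adduct of 17 (not isolated) | CC(C)=CCc1c(OCC=C)ccc2c1OC[C@@H](c1ccc3c(c1OCC=C)C=CC(C)(C)O3)N(C2)N(OCc1ccccc1)C(=O)c1ccc(cc1)C(F)(F)F | intermediate
20 | cyclic 1,1-diazene (not isolated) | CC(C)=CCc1c(OCC=C)ccc2c1OC[C@@H](c1ccc3c(c1OCC=C)C=CC(C)(C)O3)[N+](=[N-])C2 | intermediate
21 | singlet 1,6-diradical at C3 and C4, configuration held by conformational memory (not isolated) | CC(C)=CCc1c(OCC=C)ccc([CH2])c1OC[CH]c1ccc2c(c1OCC=C)C=CC(C)(C)O2 | intermediate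
22 | (3R)-7,2'-di-O-allyl ether of the target | CC(C)=CCc1c(OCC=C)ccc2c1OC[C@@H](c1ccc3c(c1OCC=C)C=CC(C)(C)O3)C2 | intermediate
23 | target, (3R)-isoflavan CNP0263294.2 | CC(C)=CCc1c(O)ccc2c1OC[C@@H](c1ccc3c(c1O)C=CC(C)(C)O3)C2 | target

**Step count**

Total step count: 11.
Longest linear sequence: 9 (steps 3 to 11, from 5). The ring A branch (steps 1 and 2) joins at step 6.

**Steps most likely to fail**

Step 10.
- What may go wrong: amination of the hindered, α-branched amine may be slow, and the 1,1-diazene may tautomerise to a hydrazone. Intramolecular hydrogen transfer may compete with recombination. Above all, the C3 configuration may partly leak if rotation about C2–C3 competes with collapse of the radical pair.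
- Fallback: it sets out from 17 and comes back at 22. It activates the nitrogen with a very small electrophile and generates the N2-losing species reductively instead of by electrophilic amination. tert-Butyl nitrite (CH2Cl2, rt) should give the N-nitrosamine F1. Sodium dithionite in aqueous ethanolic NaOH (60 °C) should then reduce it to the N-amino level, from which N2 is lost with the same seven-to-six ring contraction. This is the classical variant on which retention was established for cis- and trans-2,6-diarylpiperidines.

Step 8.
- What may go wrong: condensation of the ortho-substituted ketone may be incomplete. Facial selectivity may be poor if the ketimine reacts through both C=N geometries. The titanium Lewis acid may cause exchange at the electron-rich acetal.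
- Fallback: it sets out from 11 and comes back at 17. It replaces the auxiliary on an open-chain ketimine by catalysis on a cyclic imine of fixed geometry.
  - Chemoselective reduction of the aldehyde (NaBH(OAc)3) should give the hydroxymethyl ketone F2.
  - DPPA/DBU should give the benzylic azide F3.
  - PPh3 (Staudinger reaction, then intramolecular aza-Wittig reaction) should give the cyclic ketimine F4.
  - Noyori–Ikariya transfer hydrogenation (Ru–TsDPEN, HCO2H/Et3N), which leaves isolated alkenes alone, should reduce F4 to 17. The catalyst antipode is chosen for the (R)-amine.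

Step 6.
- What may go wrong: the newly formed aryloxy ketone may undergo base-induced intramolecular aldol condensation onto the ortho aldehyde, with loss of both carbonyl groups to a benzofuran.
- Fallback: it sets out from 4 and comes back at 12, skipping 11. The electrophilic aldehyde is removed before any base is used. Ethylene glycol with catalytic PPTS (benzene, water separator) should convert 4 into the phenol acetal F5. F5 is then alkylated with 10 (K2CO3, acetone, rt) to give 12 directly.

**Further compounds**

F1 | step 10 | (3R)-N-nitroso derivative of 17 | CC(C)=CCc1c(OCC=C)ccc2c1OC[C@@H](c1ccc3c(c1OCC=C)C=CC(C)(C)O3)N(N=O)C2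
F2 | step 8 | hydroxymethyl ketone (aldehyde of 11 reduced) | CC(C)=CCc1c(OCC=C)ccc(CO)c1OCC(=O)c1ccc2c(c1OCC=C)C=CC(C)(C)O2
F3 | step 8 | benzylic azide | CC(C)=CCc1c(OCC=C)ccc(CN=[N+]=[N-])c1OCC(=O)c1ccc2c(c1OCC=C)C=CC(C)(C)O2
F4 | step 8 | 3-aryl-2,5-dihydro-1,4-benzoxazepine, cyclic ketimine | CC(C)=CCc1c(OCC=C)ccc2c1OCC(c1ccc3c(c1OCC=C)C=CC(C)(C)O3)=NC2
F5 | step 6 | 3-(allyloxy)-6-(1,3-dioxolan-2-yl)-2-(3-methylbut-2-enyl)phenol | CC(C)=CCc1c(OCC=C)ccc(C2OCCO2)c1O
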